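**Retrosynthetic overview**
1. Both furan bonds of the dibenzofuran (aryl–aryl C–C and aryl–O) are cut in one operation. This also opens the 18-membered ring and leads back to an acyclic bis(bibenzyl) triol.
2. In that triol, ring D is a free, locally C2v-symmetric 5-alkylresorcinol and ring C is a 4-bromo-3-fluorophenyl group. In the forward direction, palladium C-arylation through a cyclohexadienone followed by fluoride displacement breaks the symmetry of ring D.
3. The triol comes from its trimethyl ether (BBr3), and that ether comes from an (E,E)-bis-stilbene (diimide, which spares C–Br).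
4. The bis-stilbene comes from two Horner–Wadsworth–Emmons olefinations and one SNAr diaryl ether synthesis (rings A–O–B), starting from isovanillin and 4-fluorobenzaldehyde.
5. Ring order: no ring is formed until the last flask. There the macrocycle closes first and the furan second.

Assumption: the SMILES shows no stereocentre and no fixed axis or plane of chirality, so asterelin A is made as the single constitution drawn and needs no stereocontrol.

**Step 1**
Reactants: 1 4-bromo-3-fluorobenzyl bromide; 2 triethyl phosphite; 3 isovanillin (3-hydroxy-4-methoxybenzaldehyde)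
Product: 5 (E)-5-[2-(4-bromo-3-fluorophenyl)ethenyl]-2-methoxyphenol, via diethyl (4-bromo-3-fluorobenzyl)phosphonate 4 (not isolated)
Conditions: 1 + 2 (1.2 equiv), neat, 140 °C, 3 h, volatiles off in vacuo; then 3, KOtBu (2.5 equiv), DMF, 0 °C to rt; dil. HCl quench
Reagents that add atoms: none
Why: A Michaelis–Arbuzov reaction gives phosphonate 4, whose carbanion undergoes Horner–Wadsworth–Emmons olefination with the aldehyde of 3 (the extra base parks the phenol as a meta, non-conjugated phenoxide), giving the E-alkene, whose geometry does not matter because it is saturated later.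

**Step 2**
Reactants: 5 (E)-5-[2-(4-bromo-3-fluorophenyl)ethenyl]-2-methoxyphenol; 6 4-fluorobenzaldehyde
Product: 7 4-{5-[(E)-2-(4-bromo-3-fluorophenyl)ethenyl]-2-methoxyphenoxy}benzaldehyde
Conditions: K2CO3 (2 equiv), DMF, 120 °C, 12 h
Reagents that add atoms: none
Why: This is nucleophilic aromatic substitution through a Meisenheimer complex, in which only the fluoride para to the formyl group is activated, so the C–F and C–Br bonds of ring C stay intact.

**Step 3**
Reactants: 7 4-{5-[(E)-2-(4-bromo-3-fluorophenyl)ethenyl]-2-methoxyphenoxy}benzaldehyde; 8 diethyl (3,5-dimethoxybenzyl)phosphonate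
Product: 9 1-bromo-4-[(E)-2-(3-{4-[(E)-2-(3,5-dimethoxyphenyl)ethenyl]phenoxy}-4-methoxyphenyl)ethenyl]-2-fluorobenzene
Conditions: 8 (1.2 equiv), KOtBu (1.5 equiv), THF, 0 °C to rt; dil. HCl quench
Reagents that add atoms: none
Why: Horner–Wadsworth–Emmons olefination of a non-enolisable aromatic aldehyde with a benzylic phosphonate reliably gives the E-stilbene and touches nothing else in 7.

**Step 4**
Reactants: 9 the (E,E)-bis-stilbene
Product: 10 1-bromo-4-[2-(3-{4-[2-(3,5-dimethoxyphenyl)ethyl]phenoxy}-4-methoxyphenyl)ethyl]-2-fluorobenzene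
Conditions: TsNHNH2 (20 equiv, in portions), NaOAc (20 equiv), DME/H2O, reflux, 36 h
Reagents that add atoms: none
Why: In this diimide reduction the HN=NH made in situ delivers H2 concertedly to both non-polar C=C bonds and, unlike heterogeneous hydrogenation, cannot cleave the aryl C–Br or C–F bonds.

**Step 5**
Reactants: 10 the bis(bibenzyl) trimethyl ether
Product: 11 5-[2-(4-{5-[2-(4-bromo-3-fluorophenyl)ethyl]-2-hydroxyphenoxy}phenyl)ethyl]benzene-1,3-diol
Conditions: BBr3 (9 equiv), CH2Cl2, −78 °C to rt; then H2O, 0 °C
Reagents that add atoms: none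
Why: Lewis-acid aryl methyl ether cleavage (O–B complexation, then bromide attack at methyl) removes all three methyl groups, while the diaryl ether and the aryl halides are inert.

**Step 6**
Reactants: 11 the acyclic bromo-fluoro triol
Product: 14 asterelin A, via macrocyclic cyclohexadienone 12 (not isolated), via macrocyclic fluorobiaryl triol 13 (not isolated)
Conditions: Pd(OAc)2 (15 mol %), 2-dicyclohexylphosphino-2',6'-diisopropoxybiphenyl (RuPhos, 30 mol %), Cs2CO3 (6 equiv), degassed DMA, 11 added by syringe pump over 10 h (final 2 mM), 110 °C; then 150 °C, 6 h; dil. HCl work-up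
Reagents that add atoms: none
Why: Proposed new method: zerovalent palladium inserts into the C–Br bond of ring C (helped by the ortho fluorine), the caesium resorcinolate of ring D, which behaves like the enolate of a vinylogous 1,3-diketone, replaces bromide on divalent palladium and slips from O to the carbon that is ortho to one oxygen and para to the other, and C–C reductive elimination gives cyclohexadienone 12 (ring D dearomatised), which tautomerises to biaryl 13, whose ortho phenoxide then displaces the neighbouring fluoride by intramolecular SNAr at 150 °C to close the furan; the two hydroxyls and the two reactive C–H positions of ring D are homotopic, so either pair gives the same product, attack at the carbon between the two oxygens would need a para,para'-bridged biphenyl in a 20-membered ring and is excluded by strain, the ring B phenoxide cannot reach ring C, and a dicyclohexylbiaryl phosphine does not promote C–O reductive elimination; the closest known reaction types are the palladium-catalysed arylative dearomatisation of tethered phenols, the palladium-catalysed annulation of phenols and naphthols with o-dihalobenzenes to dibenzofurans, the copper-catalysed Hurtley C-arylation of resorcinol at C-4, and the base-mediated cyclisation of 2'-fluorobiphenyl-2-ols.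

**Compound list**
1 | 4-bromo-3-fluorobenzyl bromide | BrCc1ccc(Br)c(F)c1 | starting material
2 | triethyl phosphite | CCOP(OCC)OCC | starting material
3 | isovanillin (3-hydroxy-4-methoxybenzaldehyde) | COc1ccc(C=O)cc1O | starting material
4 | diethyl (4-bromo-3-fluorobenzyl)phosphonate | CCOP(=O)(Cc1ccc(Br)c(F)c1)OCC | intermediate
5 | (E)-5-[2-(4-bromo-3-fluorophenyl)ethenyl]-2-methoxyphenol | COc1ccc(/C=C/c2ccc(Br)c(F)c2)cc1O | intermediate
6 | 4-fluorobenzaldehyde | O=Cc1ccc(F)cc1 | starting material
7 | 4-{5-[(E)-2-(4-bromo-3-fluorophenyl)ethenyl]-2-methoxyphenoxy}benzaldehyde | COc1ccc(/C=C/c2ccc(Br)c(F)c2)cc1Oc1ccc(C=O)cc1 | intermediate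
8 | diethyl (3,5-dimethoxybenzyl)phosphonate | CCOP(=O)(Cc1cc(OC)cc(OC)c1)OCC | starting material
9 | 1-bromo-4-[(E)-2-(3-{4-[(E)-2-(3,5-dimethoxyphenyl)ethenyl]phenoxy}-4-methoxyphenyl)ethenyl]-2-fluorobenzene | COc1ccc(/C=C/c2ccc(Br)c(F)c2)cc1Oc1ccc(/C=C/c2cc(OC)cc(OC)c2)cc1 | intermediate
10 | 1-bromo-4-[2-(3-{4-[2-(3,5-dimethoxyphenyl)ethyl]phenoxy}-4-methoxyphenyl)ethyl]-2-fluorobenzene | COc1ccc(CCc2ccc(Br)c(F)c2)cc1Oc1ccc(CCc2cc(OC)cc(OC)c2)cc1 | intermediate
11 | 5-[2-(4-{5-[2-(4-bromo-3-fluorophenyl)ethyl]-2-hydroxyphenoxy}phenyl)ethyl]benzene-1,3-diol | Oc1ccc(CCc2ccc(Br)c(F)c2)cc1Oc1ccc(CCc2cc(O)cc(O)c2)cc1 | intermediate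
12 | 2,5-cyclohexadienone tautomer of 13 (ring D has C=O para to the new sp3 C–H that carries ring C; this centre is racemic and is erased on tautomerisation) | O=C1C=C2C(C(O)=C1)c1ccc(cc1F)CCc1ccc(O)c(c1)Oc1ccc(cc1)CC2 | intermediate
13 | 18-membered fluorobiaryl triol (asterelin A with the furan C–O bond open: OH on ring D and F on ring C at the two carbons the furan oxygen will bridge) | Oc1cc2c(c(O)c1)-c1ccc(cc1F)CCc1ccc(O)c(c1)Oc1ccc(cc1)CC2 | intermediate
14 | asterelin A | Oc1cc2c3c(c1)oc1cc(ccc13)CCc1ccc(O)c(c1)Oc1ccc(cc1)CC2 | target

**Total step count:** 6. **Longest linear sequence:** 6 (1 → 5 → 7 → 9 → 10 → 11 → 14).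

**Three steps most likely to fail**

Step 6 may give oligomers, protodebromination or O-arylation instead of the macrocyclic C-arylation. The fallback sets out from 10 and comes back at 13. It does not rely on the innate nucleophilicity of the free resorcinol. Instead, both coupling carbons are pre-functionalised under methyl protection.
- Miyaura borylation of the aryl bromide of 10 (B2pin2, PdCl2(dppf), KOAc, dioxane, 90 °C) gives the ring C pinacol boronate F1.
- NBS (1.0 equiv, MeCN, 0 °C) brominates the most electron-rich ring D, para to one methoxy group and ortho to the chain, giving the bromo boronate F2.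
- An intramolecular Suzuki–Miyaura coupling (Pd(OAc)2, SPhos, K3PO4, dioxane/H2O, 2 mM, 90 °C) gives the macrocyclic fluorobiaryl trimethyl ether F3.
- BBr3 then gives 13, now isolated, which is closed to 14 with Cs2CO3 in DMA at 150 °C, as in the second half of step 6.

Step 1 may be sluggish or low-yielding, because the olefination is run in one pot on an unprotected hydroxy aldehyde. The fallback sets out from 4 (made from 1 and 2 as before, but isolated) and comes back at 9. The order of bond formation is reversed, so no free phenol ever meets the phosphonate anion.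
- Commercial pterostilbene is O-arylated with commercial (5-formyl-2-methoxyphenyl)boronic acid by Chan–Lam–Evans coupling (Cu(OAc)2, pyridine, 4 Å sieves, CH2Cl2, air, rt). This gives 3-{4-[(E)-2-(3,5-dimethoxyphenyl)ethenyl]phenoxy}-4-methoxybenzaldehyde F4.
- Horner–Wadsworth–Emmons olefination of that aldehyde with 4 (KOtBu, THF) gives 9 directly, bypassing 5 and 7.

Step 4 may stop short of complete double reduction, giving mixtures that are hard to separate. The fallback sets out from 9 and comes back at 13. The C–Br bond is exchanged before the reduction, so ordinary hydrogenation becomes possible.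
- Miyaura borylation of 9 (B2pin2, PdCl2(dppf), KOAc, dioxane, 90 °C) gives the bis-stilbene pinacol boronate F5.
- Hydrogenation over Pd/C (H2, 1 atm, EtOAc, rt) leaves the C–B bond untouched and gives the ring C pinacol boronate F1.
- From there the sequence described above, through the bromo boronate F2 and the macrocyclic fluorobiaryl trimethyl ether F3, leads to 13.

**Further compounds**
F1 | step 6 | ring C pinacol boronate of 10 (Bpin in place of Br) | COc1ccc(CCc2ccc(B3OC(C)(C)C(C)(C)O3)c(F)c2)cc1Oc1ccc(CCc2cc(OC)cc(OC)c2)cc1
F2 | step 6 | bromo boronate (F1 with Br on ring D ortho to the chain and para to one OMe) | COc1ccc(CCc2ccc(B3OC(C)(C)C(C)(C)O3)c(F)c2)cc1Oc1ccc(CCc2cc(OC)cc(OC)c2Br)cc1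
F3 | step 6 | macrocyclic fluorobiaryl trimethyl ether (tri-O-methyl 13) | COc1cc2c(c(OC)c1)-c1ccc(cc1F)CCc1ccc(OC)c(c1)Oc1ccc(cc1)CC2
F4 | step 1 | 3-{4-[(E)-2-(3,5-dimethoxyphenyl)ethenyl]phenoxy}-4-methoxybenzaldehyde | COc1ccc(C=O)cc1Oc1ccc(/C=C/c2cc(OC)cc(OC)c2)cc1
F5 | step 4 | bis-stilbene pinacol boronate (9 with Bpin in place of Br) | COc1ccc(/C=C/c2ccc(B3OC(C)(C)C(C)(C)O3)c(F)c2)cc1Oc1ccc(/C=C/c2cc(OC)cc(OC)c2)cc1
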